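## Retrosynthetic overview

1. The ten-membered ring is closed last, at C9–C10: the primary C9 radical of an iodomethyl lactone adds 10-endo-dig to a methyl ynone. H-transfer to the vinyl radical gives the (Z)-enone, and the product is the natural product itself.
2. The cyclisation precursor comes from an indium Barbier union at C6–C7 of an α-acyloxy aldehyde (C2–C6, already carrying the ynone and the epoxyangelate) with a 3-(bromomethyl)-5-(iodomethyl)butenolide. This sets C6 and C7 and creates the exocyclic methylene.
3. Aldehyde half: (R)-hydroxymethylbutenolide → cuprate (C4 methyl) → alkynyl-lithium lactone opening (ynone, and only the C5 hydroxyl freed) → esterification → direct oxidation of the silyl ether. The acid comes from Sharpless epoxidation of angelyl alcohol.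
4. Butenolide half: (S)-but-3-ene-1,2-diol → iodohydrin → 2-(bromomethyl)acrylate → ring-closing metathesis.
5. Ring order: oxirane → butenolide (becomes the α-methylene lactone in the Barbier step) → ten-membered carbocycle.

Locants used below: C2 ring ketone; C1=C10 enone (C14 methyl on C10); C3 CH2; C4 CHMe; C5 CH–O-acyl; C6 CHOH; C7/C8 ring fusion (C8–O); C9 CH2; C11=C13 methylene; C12 lactone C=O.

Assumption: (R)-5-(hydroxymethyl)furan-2(5H)-one and (Z)-2-methylbut-2-en-1-ol are taken as catalogue compounds (both are less common than their S and E counterparts).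

## Route

**Step 1**
Reactants: 1, (Z)-2-methylbut-2-en-1-ol
Product: 2, [(2S,3R)-2,3-dimethyloxiran-2-yl]methanol
Conditions: Ti(OiPr)4 (10 mol%), L-(+)-DIPT (12 mol%), t-BuOOH, 4 Å MS, CH2Cl2, −20 °C
Reagents that add atoms: tert-butyl hydroperoxide, CC(C)(C)OO (epoxide O)
Why: Katsuki–Sharpless asymmetric epoxidation; L-(+)-tartrate gives the 2S face (the same sense as nerol → (2S,3R)-epoxynerol) and syn O-transfer keeps the 3-methyl cis to CH2OH, so both oxirane stereocentres are set here.

**Step 2**
Reactants: 2, [(2S,3R)-2,3-dimethyloxiran-2-yl]methanol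
Product: 3, (2R,3R)-2,3-dimethyloxirane-2-carboxylic acid ((2R,3R)-epoxyangelic acid)
Conditions: RuCl3·xH2O (2 mol%), NaIO4, MeCN/EtOAc/H2O, rt
Reagents that add atoms: sodium periodate, [Na+].[O-]I(=O)(=O)=O, with water, O (oxygen source)
Why: RuO4 oxidation of a 2,3-epoxy alcohol to the glycidic acid leaves both stereocentres untouched (C2 changes from S to R only through CIP priorities).

**Step 3**
Reactants: 4, (R)-5-(hydroxymethyl)furan-2(5H)-one
Product: 5, (R)-5-{[(triethylsilyl)oxy]methyl}furan-2(5H)-one
Conditions: TESCl, imidazole, CH2Cl2, 0 °C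
Reagents that add atoms: chlorotriethylsilane, CC[Si](Cl)(CC)CC
Why: Routine silylation; TES is chosen because a primary TES ether can later be oxidised directly to the aldehyde.

**Step 4**
Reactants: 5, (R)-5-{[(triethylsilyl)oxy]methyl}furan-2(5H)-one
Product: 6, (4R,5R)-4-methyl-5-{[(triethylsilyl)oxy]methyl}oxolan-2-one (trans)
Conditions: Me2CuLi (from MeLi, CuI), Et2O, −78 → −40 °C
Reagents that add atoms: lithium dimethylcuprate, [Li+].C[Cu-]C (from methyllithium, [Li]C)
Why: Gilman conjugate addition to a γ-substituted butenolide occurs anti to the C5 substituent, giving the trans lactone and so the C4 methyl anti to the C5 oxygen.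

**Step 5**
Reactants: 6, (4R,5R)-4-methyl-5-{[(triethylsilyl)oxy]methyl}oxolan-2-one; 7, 1-propynyllithium
Product: 8, (6R,7R)-7-hydroxy-6-methyl-8-[(triethylsilyl)oxy]oct-2-yn-4-one (in equilibrium with its cyclic hemiketal)
Conditions: 7 (1.3 equiv), BF3·OEt2, THF, −78 °C; AcOH/THF quench at −78 °C
Reagents that add atoms: 1-propynyllithium (7), CC#C[Li]
Why: BF3-assisted mono-addition of an alkynyl-lithium to a γ-lactone stops at the tetrahedral intermediate and gives the ynone on work-up, freeing only the C5 hydroxyl while C6 stays silylated, which differentiates the two oxygens without a protecting-group exchange.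

**Step 6**
Reactants: 8, (6R,7R)-7-hydroxy-6-methyl-8-[(triethylsilyl)oxy]oct-2-yn-4-one; 3, (2R,3R)-2,3-dimethyloxirane-2-carboxylic acid
Product: 9, (2R,3R)-3-methyl-5-oxo-1-[(triethylsilyl)oxy]oct-6-yn-2-yl (2R,3R)-2,3-dimethyloxirane-2-carboxylate
Conditions: 3, 2,4,6-trichlorobenzoyl chloride, Et3N, THF; then 8, DMAP, toluene, rt
Reagents that add atoms: none (all new atoms come from reactant 3)
Why: Yamaguchi esterification acylates the open-chain secondary alcohol with the hindered α-quaternary epoxy acid with retention at every stereocentre, and the deactivated oxirane survives the mixed-anhydride conditions.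

**Step 7**
Reactants: 9, the TES ether ester from step 6
Product: 10, (2R,3R)-3-methyl-1,5-dioxooct-6-yn-2-yl (2R,3R)-2,3-dimethyloxirane-2-carboxylate
Conditions: (COCl)2, DMSO, CH2Cl2, −78 → −40 °C; then i-Pr2NEt, −78 → 0 °C; pH 7 work-up, used crude
Reagents that add atoms: none
Why: Swern conditions oxidise primary TES ethers directly to aldehydes, and cold treatment with a hindered base avoids epimerising the α-acyloxy centre.

**Step 8**
Reactants: 11, (S)-but-3-ene-1,2-diol
Product: 12, (S)-1-iodobut-3-en-2-ol
Conditions: I2, PPh3, imidazole, CH2Cl2, 0 °C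
Reagents that add atoms: iodine, II
Why: Appel/Garegg-type iodination is selective for the primary hydroxyl of a terminal 1,2-diol and does not touch the carbinol stereocentre.

**Step 9**
Reactants: 12, (S)-1-iodobut-3-en-2-ol; 13, 2-(bromomethyl)acrylic acid
Product: 14, (S)-1-iodobut-3-en-2-yl 2-(bromomethyl)prop-2-enoate
Conditions: 13, (COCl)2, cat. DMF, CH2Cl2, 0 °C; then 12, 2,6-lutidine, −20 → 0 °C
Reagents that add atoms: none (all new atoms come from reactant 13)
Why: Acid-chloride acylation with a hindered, non-nucleophilic base avoids SN2′ attack on the allylic bromide and epoxide closure of the iodohydrin.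

**Step 10**
Reactants: 14, (S)-1-iodobut-3-en-2-yl 2-(bromomethyl)prop-2-enoate
Product: 15, (S)-3-(bromomethyl)-5-(iodomethyl)furan-2(5H)-one
Conditions: Hoveyda–Grubbs II (5 mol%), toluene (5 mM), 80 °C
Reagents that add atoms: none
Why: Ring-closing metathesis of an allylic-alcohol acrylate gives the butenolide (as for methacrylates → α-substituted butenolides) with loss of ethylene and no change at the stereocentre.

**Step 11**
Reactants: 10, the aldehyde from step 7; 15, (S)-3-(bromomethyl)-5-(iodomethyl)furan-2(5H)-one
Product: 16, (1R,2R,3R)-1-hydroxy-1-[(2S,3R)-2-(iodomethyl)-4-methylidene-5-oxooxolan-3-yl]-3-methyl-5-oxooct-6-yn-2-yl (2R,3R)-2,3-dimethyloxirane-2-carboxylate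
Conditions: In powder (1.5 equiv), THF/H2O 3:1, rt
Reagents that add atoms: none
Why: Indium Barbier allylation; the allylindium formed at CH2Br attacks the aldehyde (faster than the ynone, and without touching the primary iodide) through C7 anti to the CH2I group (7,8-trans), and the chair transition state of this ring-locked, E-type allyl unit with the aldehyde chain equatorial gives the 6R carbinol while the double bond moves to the exocyclic position.

**Step 12 (key step)**
Reactants: 16, the iodo-lactone ynone from step 11
Product: 17, Vicolide D, (3aR,4R,5R,6R,9Z,11aR)-4-hydroxy-6,10-dimethyl-3-methylidene-2,8-dioxo-2,3,3a,4,5,6,7,8,11,11a-decahydrocyclodeca[b]furan-5-yl (2R,3R)-2,3-dimethyloxirane-2-carboxylate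
Conditions: (TMS)3SiH (1.3 equiv) and AIBN (0.3 equiv) added with 16 by syringe pump over 12 h to PhH at 80 °C, final concentration 1 mM
Reagents that add atoms: none ((TMS)3SiH supplies only H)
Why: Proposed new method: iodine abstraction gives the nucleophilic primary C9 radical, which adds 10-endo-dig to the electrophilic β-carbon (C10) of the ynone, and the resulting α-acyl vinyl radical takes H from the silane on the side of the small methyl group, which together with the ring constraint gives the (Z)-enone; the closest known reaction type is silane- or stannane-mediated endo radical macrocyclisation (Giese addition) of ω-iodoalkyl enones and ynones, established for larger rings, and here the trans-lactone geometry disfavours 1,5-H transfer, iodo-etherification and addition to the methylene lactone. C8 changes from S to R only through CIP priorities.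

## Compound list

1 | (Z)-2-methylbut-2-en-1-ol | C/C=C(/C)CO | starting material
2 | [(2S,3R)-2,3-dimethyloxiran-2-yl]methanol | OC[C@]1(C)O[C@@H]1C | intermediate
3 | (2R,3R)-2,3-dimethyloxirane-2-carboxylic acid | OC(=O)[C@]1(C)O[C@@H]1C | intermediate
4 | (R)-5-(hydroxymethyl)furan-2(5H)-one | OC[C@@H]1OC(=O)C=C1 | starting material
5 | (R)-5-{[(triethylsilyl)oxy]methyl}furan-2(5H)-one | CC[Si](CC)(CC)OC[C@@H]1OC(=O)C=C1 | intermediate
6 | (4R,5R)-4-methyl-5-{[(triethylsilyl)oxy]methyl}oxolan-2-one | O=C1C[C@@H](C)[C@@H](O1)CO[Si](CC)(CC)CC | intermediate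
7 | 1-propynyllithium | CC#C[Li] | starting material
8 | (6R,7R)-7-hydroxy-6-methyl-8-[(triethylsilyl)oxy]oct-2-yn-4-one | CC#CC(=O)C[C@@H](C)[C@@H](O)CO[Si](CC)(CC)CC | intermediate
9 | (2R,3R)-3-methyl-5-oxo-1-[(triethylsilyl)oxy]oct-6-yn-2-yl (2R,3R)-2,3-dimethyloxirane-2-carboxylate | CC#CC(=O)C[C@@H](C)[C@@H](OC(=O)[C@]1(C)O[C@@H]1C)CO[Si](CC)(CC)CC | intermediate
10 | (2R,3R)-3-methyl-1,5-dioxooct-6-yn-2-yl (2R,3R)-2,3-dimethyloxirane-2-carboxylate | CC#CC(=O)C[C@@H](C)[C@@H](OC(=O)[C@]1(C)O[C@@H]1C)C=O | intermediate
11 | (S)-but-3-ene-1,2-diol | OC[C@@H](O)C=C | starting material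
12 | (S)-1-iodobut-3-en-2-ol | C=C[C@@H](CI)O | intermediate
13 | 2-(bromomethyl)acrylic acid | C=C(CBr)C(=O)O | starting material
14 | (S)-1-iodobut-3-en-2-yl 2-(bromomethyl)prop-2-enoate | C=C[C@@H](CI)OC(=O)C(=C)CBr | intermediate
15 | (S)-3-(bromomethyl)-5-(iodomethyl)furan-2(5H)-one | O=C1O[C@H](CI)C=C1CBr | intermediate
16 | (1R,2R,3R)-1-hydroxy-1-[(2S,3R)-2-(iodomethyl)-4-methylidene-5-oxooxolan-3-yl]-3-methyl-5-oxooct-6-yn-2-yl (2R,3R)-2,3-dimethyloxirane-2-carboxylate | C=C1C(=O)O[C@H](CI)[C@H]1[C@@H](O)[C@H](OC(=O)[C@]2(C)O[C@@H]2C)[C@H](C)CC(=O)C#CC | intermediate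
17 | Vicolide D | C=C1C(=O)O[C@@H]2C/C(C)=C\C(=O)C[C@@H](C)[C@@H](OC(=O)[C@]3(C)O[C@@H]3C)[C@H](O)[C@@H]12 | target

## Summary

Total steps: 12. Longest linear sequence: 7 (steps 3, 4, 5, 6, 7, 11, 12).

Steps most likely to fail, with fallbacks:

1. **Step 12 (10-endo-dig radical macrocyclisation).** Premature reduction of the C9 radical, intermolecular addition to the methylene lactone, or E/Z leakage could dominate. Fallback: reverse the order of the two unions. Form C9–C10 first by an intermolecular Giese addition of the iodomethyl butenolide (allylic position carried as the acetate) to ynone 9 with C6 still silylated. Then unveil the C6 aldehyde and close the ring at C6–C7 by an intramolecular In or CrCl2 Barbier allylation.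
2. **Step 11 (Barbier union).** The α-acyloxy aldehyde may follow its Felkin preference against the reagent-controlled chair, or the ester may migrate from O5 to O6. Fallback: protect the C5 hydroxyl of 8 as a PMB ether instead of esterifying, run the coupling under Zn/chelation control (which favours the required 5,6-syn diol), and install the epoxyangelate after ring closure with C6 temporarily silylated.
3. **Step 10 (RCM to the bromomethyl butenolide).** The 1,1-disubstituted acrylate and the allylic bromide may slow or poison the catalyst. Fallback: a non-metathesis construction of 15. Open (S)-epichlorohydrin with an acetylide to (S)-1-chloropent-4-yn-2-ol, carry out Pd-catalysed cyclocarbonylation to the α-methylene-γ-(chloromethyl) lactone, add Br2 and eliminate HBr to the 3-(bromomethyl)butenolide, and perform the Finkelstein exchange to the iodide after the Barbier step.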